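**Plan**

1. Retrosynthesis (each ring numbered as a chroman: O1, C2, C3, C4, C4a, C5–C8, C8a): cut C6–CH of ring A (phenol plus o-quinone methide of ring B), then C6–CH of ring B (phenol plus 6-methylheptanal), both C8–acyl bonds, and in each pyran ring O1–C8a and C3–C4.
2. Enabling feature: in each phloroglucinol ring the oxygen-bearing carbons C5, C7 and C8a are mutually meta, and C8a is ortho to C4a, which carries C4. With F in place of O this is a 2,4,6-trifluorobenzyl unit (benzylic nucleophile at C4, SNAr carbon at C8a), and O1–C2(CH3)2–C3 is 2,2-dimethyloxirane.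
3. Forward: one [3+3] annulation gives 5,7-difluoro-2,2-dimethylchroman, which supplies the pyran ring of both halves. The fluorines direct lithiation to C6 (temporary benzyl ester), the ester activates both C–F bonds for exchange with benzyloxide, and C8, the only free position, is brominated and then acylated through the aryllithium (ring A) or the arylmagnesium chloride (ring B).
4. Hydrogenolysis and decarboxylation remove the benzyl groups and the ester and free C6. The ring B phenol is joined to 6-methylheptanal as a sulfone, which is coupled with the ring A phenol last.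
5. Stereochemistry: the acyl centre comes from (R)-2-methylbutanoic acid (Weinreb amide, no strong base after ketone formation). The (R) bridge is set in the last step by a cinchona squaramide that controls the face of the ring B o-quinone methide.

Key step: step 1

Assumption: the squaramide in step 11 is 3-[3,5-bis(trifluoromethyl)anilino]-4-(6'-methoxycinchonan-9-ylamino)cyclobut-3-ene-1,2-dione (9-epi, quinine- or quinidine-derived); the catalyst type is taken by analogy with phenol additions to o-quinone methides, and the sense of induction is to be established on the first run.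
Assumption: 6-methylheptanal is taken as a catalogue aldehyde.

**Route**

Step 1
Reactants: 1 2,4,6-trifluorobenzyl bromide; 2 2,2-dimethyloxirane
Product: 6 5,7-difluoro-2,2-dimethylchroman, via benzylic Grignard reagent 3 (not isolated), via magnesium alkoxide 4 (not isolated), via potassium alkoxide 5 (not isolated)
Conditions: Mg, 2-MeTHF, 0 °C → rt; CuI (10 mol %), 2, −20 °C → rt; then KHMDS, DMPU, 60 °C
Reagents that add atoms: none
Why: Magnesium insertion into the benzylic C–Br bond of 1 gives 3, which under CuI catalysis opens 2 by SN2 attack at its CH2 carbon (C3–C4 bond) to give the tertiary alkoxide 4; exchange of the counter-ion for potassium (5) lets the alkoxide add to the ortho C–F carbon, and loss of fluoride from the Meisenheimer intermediate closes O1–C8a. The closest known reaction types are the copper-catalysed opening of 2,2-disubstituted oxiranes by Grignard reagents and the intramolecular SNAr etherification of fluoroarenes to chromans, run here in one flask as a formal [3+3] annulation. The pyran ring closes in the 6-exo-trig mode (attack on the aromatic carbon with the C–F bond outside the new ring), and no stereocentre is formed. The step needs attack at the CH2 and not the quaternary carbon of 2, which is secured sterically, while copper catalysis at low temperature outruns magnesium-halide-induced isomerisation of the oxirane to isobutyraldehyde. It also needs a single ring-closure site: the two ortho C–F bonds are equivalent by symmetry and the para one cannot be reached, so only one chroman can form. The two remaining fluorines sit meta to the attacked carbon and stabilise the anionic σ-complex inductively, and once the alkoxy group is in place the ring is deactivated, so substitution stops.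

Step 2
Reactants: 6 5,7-difluoro-2,2-dimethylchroman
Product: 8 benzyl 5,7-difluoro-2,2-dimethylchroman-6-carboxylate, via aryllithium 7 (not isolated)
Conditions: n-BuLi, THF, −78 °C; then ClCO2Bn, −78 °C → rt
Reagents that add atoms: benzyl chloroformate, O=C(Cl)OCc1ccccc1
Why: Directed ortho-lithiation should occur at C6, the C–H flanked by two fluorines and the most acidic in the ring, and the aryllithium is acylated by the chloroformate at −78 °C before it can lose LiF.

Step 3
Reactants: 8 benzyl 5,7-difluoro-2,2-dimethylchroman-6-carboxylate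
Product: 9 benzyl 5,7-bis(benzyloxy)-2,2-dimethylchroman-6-carboxylate
Conditions: BnOH, NaH, DMF, 0 → 60 °C
Reagents that add atoms: benzyl alcohol, OCc1ccccc1
Why: Double SNAr, since both C–F bonds are ortho to the ester carbonyl, and attack of benzyloxide on the benzyl ester is degenerate transesterification.

Step 4
Reactants: 9 benzyl 5,7-bis(benzyloxy)-2,2-dimethylchroman-6-carboxylate
Product: 10 benzyl 5,7-bis(benzyloxy)-8-bromo-2,2-dimethylchroman-6-carboxylate
Conditions: NBS, MeCN, 0 °C → rt, dark
Reagents that add atoms: N-bromosuccinimide, O=C1CCC(=O)N1Br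
Why: Electrophilic aromatic bromination at C8, the only free ring position, which is ortho to two oxygens, para to the third and meta to the ester.

Step 5
Reactants: 11 (R)-2-methylbutanoic acid
Product: 13 (2R)-N-methoxy-N,2-dimethylbutanamide, via acyl imidazole 12 (not isolated)
Conditions: 1,1'-carbonyldiimidazole, CH2Cl2, 0 °C → rt; then MeNHOMe·HCl, rt
Reagents that add atoms: N,O-dimethylhydroxylamine hydrochloride, CNOC.Cl
Why: Weinreb amide formation through the acyl imidazole, a mild activation that should leave the α-alkyl stereocentre untouched.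

Step 6
Reactants: 10 benzyl 5,7-bis(benzyloxy)-8-bromo-2,2-dimethylchroman-6-carboxylate; 13 (2R)-N-methoxy-N,2-dimethylbutanamide
Product: 16 benzyl 5,7-bis(benzyloxy)-2,2-dimethyl-8-[(2R)-2-methylbutanoyl]chroman-6-carboxylate, via aryllithium 14 (not isolated), via lithium chelate 15 (not isolated)
Conditions: n-BuLi, THF, −78 °C; then 13, −78 → −20 °C; aq. NH4Cl
Reagents that add atoms: none
Why: Bromine–lithium exchange followed by Weinreb ketone synthesis; exchange is faster than attack on the ester, which is shielded by its two ortho benzyloxy groups, and the chelate 15 releases the ketone only on quench, so the (R) α-centre never meets base as a ketone.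

Step 7
Reactants: 16 benzyl 5,7-bis(benzyloxy)-2,2-dimethyl-8-[(2R)-2-methylbutanoyl]chroman-6-carboxylate
Product: 18 (2R)-1-(5,7-dihydroxy-2,2-dimethylchroman-8-yl)-2-methylbutan-1-one, via carboxylic acid 17 (not isolated)
Conditions: H2 (1 atm), Pd/C, EtOAc, rt; filter; then toluene, 100 °C
Reagents that add atoms: none
Why: Hydrogenolysis of the two benzyl ethers and the benzyl ester, then thermal decarboxylation of the 2,6-dihydroxybenzoic acid through its keto tautomer (β-keto acid type), under neutral conditions that spare the hindered hydrogen-bonded ketone and its α-centre.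

Step 8
Reactants: 10 benzyl 5,7-bis(benzyloxy)-8-bromo-2,2-dimethylchroman-6-carboxylate; 19 N-methoxy-N,2-dimethylpropanamide
Product: 22 benzyl 5,7-bis(benzyloxy)-2,2-dimethyl-8-(2-methylpropanoyl)chroman-6-carboxylate, via arylmagnesium chloride 20 (not isolated), via magnesium chelate 21 (not isolated)
Conditions: i-PrMgCl·LiCl, THF, 0 °C → rt; then 19, 0 °C → rt; aq. NH4Cl
Reagents that add atoms: none
Why: Bromine–magnesium exchange with the LiCl-complexed isopropyl Grignard reagent, accelerated by the two oxygens ortho to bromine, gives an arylmagnesium chloride that tolerates the hindered benzyl ester at rt, and its addition to the Weinreb amide stops at the magnesium chelate 21, which releases the ketone on quench (Weinreb ketone synthesis).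

Step 9
Reactants: 22 benzyl 5,7-bis(benzyloxy)-2,2-dimethyl-8-(2-methylpropanoyl)chroman-6-carboxylate
Product: 24 1-(5,7-dihydroxy-2,2-dimethylchroman-8-yl)-2-methylpropan-1-one, via carboxylic acid 23 (not isolated)
Conditions: H2 (1 atm), Pd/C, EtOAc, rt; filter; then toluene, 100 °C
Reagents that add atoms: none
Why: Hydrogenolysis and thermal decarboxylation as in step 7.

Step 10
Reactants: 24 1-(5,7-dihydroxy-2,2-dimethylchroman-8-yl)-2-methylpropan-1-one; 25 6-methylheptanal
Product: 27 1-[5,7-dihydroxy-2,2-dimethyl-6-[6-methyl-1-(4-methylphenyl)sulfonylheptyl]chroman-8-yl]-2-methylpropan-1-one (racemic), via benzylic alcohol 26 (not isolated)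
Conditions: p-TolSO2Na, HCO2H–H2O–THF, rt
Reagents that add atoms: sodium p-toluenesulfinate, [Na+].[O-]S(=O)c1ccc(C)cc1
Why: Acid-mediated three-component sulfonylalkylation of a phenol, in which Friedel–Crafts-type hydroxyalkylation at C6 (the only free ring carbon) gives carbinol 26 and its benzylic hydroxyl is exchanged for the sulfinate sulfur in an SN1-type substitution assisted by the two flanking phenolic hydroxyls, giving a storable sulfone.

Step 11
Reactants: 27 1-[5,7-dihydroxy-2,2-dimethyl-6-[6-methyl-1-(4-methylphenyl)sulfonylheptyl]chroman-8-yl]-2-methylpropan-1-one (racemic); 18 (2R)-1-(5,7-dihydroxy-2,2-dimethylchroman-8-yl)-2-methylbutan-1-one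
Product: 29 (2R)-1-[6-[(1R)-1-[5,7-dihydroxy-2,2-dimethyl-8-(2-methylpropanoyl)chroman-6-yl]-6-methylheptyl]-5,7-dihydroxy-2,2-dimethylchroman-8-yl]-2-methylbutan-1-one, via o-quinone methide 28 (not isolated)
Conditions: quinine- or quinidine-derived squaramide (10 mol %, pseudo-enantiomer as required for the (R) bridge), aq. Na2CO3, CH2Cl2, 0 °C
Reagents that add atoms: none
Why: Base-induced 1,4-elimination of sulfinate from 27 generates 28, and the bifunctional catalyst (squaramide N–H bonds on the quinone methide carbonyl, quinuclidine on the phenol) should deliver C6 of 18 to one face in a Friedel–Crafts-type conjugate addition that sets the (R) bridge, with rearomatisation as the driving force.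

**Compound list**

1 | 2,4,6-trifluorobenzyl bromide | BrCc1c(F)cc(F)cc1F | starting material
2 | 2,2-dimethyloxirane | CC1(C)CO1 | starting material
3 | (2,4,6-trifluorobenzyl)magnesium bromide (formed in the flask) | Br[Mg]Cc1c(F)cc(F)cc1F | intermediate
4 | bromomagnesium 2-methyl-4-(2,4,6-trifluorophenyl)butan-2-olate (formed in the flask) | CC(C)(CCc1c(F)cc(F)cc1F)O[Mg]Br | intermediate
5 | potassium 2-methyl-4-(2,4,6-trifluorophenyl)butan-2-olate (formed in the flask) | CC(C)(CCc1c(F)cc(F)cc1F)[O-].[K+] | intermediate
6 | 5,7-difluoro-2,2-dimethylchroman | CC1(C)CCc2c(F)cc(F)cc2O1 | intermediate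
7 | (5,7-difluoro-2,2-dimethylchroman-6-yl)lithium (formed in the flask) | CC1(C)CCc2c(F)c([Li])c(F)cc2O1 | intermediate
8 | benzyl 5,7-difluoro-2,2-dimethylchroman-6-carboxylate | CC1(C)CCc2c(F)c(C(=O)OCc3ccccc3)c(F)cc2O1 | intermediate
9 | benzyl 5,7-bis(benzyloxy)-2,2-dimethylchroman-6-carboxylate | CC1(C)CCc2c(OCc3ccccc3)c(C(=O)OCc3ccccc3)c(OCc3ccccc3)cc2O1 | intermediate
10 | benzyl 5,7-bis(benzyloxy)-8-bromo-2,2-dimethylchroman-6-carboxylate | CC1(C)CCc2c(OCc3ccccc3)c(C(=O)OCc3ccccc3)c(OCc3ccccc3)c(Br)c2O1 | intermediate
11 | (R)-2-methylbutanoic acid | CC[C@@H](C)C(=O)O | starting material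
12 | 1-[(2R)-2-methylbutanoyl]imidazole (formed in the flask) | CC[C@@H](C)C(=O)n1ccnc1 | intermediate
13 | (2R)-N-methoxy-N,2-dimethylbutanamide | CC[C@@H](C)C(=O)N(C)OC | intermediate
14 | [5,7-bis(benzyloxy)-6-(benzyloxycarbonyl)-2,2-dimethylchroman-8-yl]lithium (formed in the flask) | CC1(C)CCc2c(OCc3ccccc3)c(C(=O)OCc3ccccc3)c(OCc3ccccc3)c([Li])c2O1 | intermediate
15 | lithium alkoxide adduct of 14 and 13, N-methoxy-N-methyl hemiaminal at the future ketone carbon (formed in the flask) | CC[C@@H](C)C(O[Li])(N(C)OC)c1c(OCc2ccccc2)c(C(=O)OCc2ccccc2)c(OCc2ccccc2)c2c1OC(C)(C)CC2 | intermediate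
16 | benzyl 5,7-bis(benzyloxy)-2,2-dimethyl-8-[(2R)-2-methylbutanoyl]chroman-6-carboxylate | CC[C@@H](C)C(=O)c1c(OCc2ccccc2)c(C(=O)OCc2ccccc2)c(OCc2ccccc2)c2c1OC(C)(C)CC2 | intermediate
17 | 5,7-dihydroxy-2,2-dimethyl-8-[(2R)-2-methylbutanoyl]chroman-6-carboxylic acid (formed in the flask) | CC[C@@H](C)C(=O)c1c(O)c(C(=O)O)c(O)c2c1OC(C)(C)CC2 | intermediate
18 | (2R)-1-(5,7-dihydroxy-2,2-dimethylchroman-8-yl)-2-methylbutan-1-one | CC[C@@H](C)C(=O)c1c(O)cc(O)c2c1OC(C)(C)CC2 | intermediate
19 | N-methoxy-N,2-dimethylpropanamide | CC(C)C(=O)N(C)OC | starting material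
20 | [5,7-bis(benzyloxy)-6-(benzyloxycarbonyl)-2,2-dimethylchroman-8-yl]magnesium chloride (formed in the flask) | CC1(C)CCc2c(OCc3ccccc3)c(C(=O)OCc3ccccc3)c(OCc3ccccc3)c([Mg]Cl)c2O1 | intermediate
21 | chloromagnesium alkoxide adduct of 20 and 19, N-methoxy-N-methyl hemiaminal at the future ketone carbon (formed in the flask) | CC(C)C(O[Mg]Cl)(N(C)OC)c1c(OCc2ccccc2)c(C(=O)OCc2ccccc2)c(OCc2ccccc2)c2c1OC(C)(C)CC2 | intermediate
22 | benzyl 5,7-bis(benzyloxy)-2,2-dimethyl-8-(2-methylpropanoyl)chroman-6-carboxylate | CC(C)C(=O)c1c(OCc2ccccc2)c(C(=O)OCc2ccccc2)c(OCc2ccccc2)c2c1OC(C)(C)CC2 | intermediate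
23 | 5,7-dihydroxy-2,2-dimethyl-8-(2-methylpropanoyl)chroman-6-carboxylic acid (formed in the flask) | CC(C)C(=O)c1c(O)c(C(=O)O)c(O)c2c1OC(C)(C)CC2 | intermediate
24 | 1-(5,7-dihydroxy-2,2-dimethylchroman-8-yl)-2-methylpropan-1-one | CC(C)C(=O)c1c(O)cc(O)c2c1OC(C)(C)CC2 | intermediate
25 | 6-methylheptanal | CC(C)CCCCC=O | starting material
26 | 1-[5,7-dihydroxy-6-(1-hydroxy-6-methylheptyl)-2,2-dimethylchroman-8-yl]-2-methylpropan-1-one, racemic (formed in the flask) | CC(C)C(=O)c1c(O)c(C(O)CCCCC(C)C)c(O)c2c1OC(C)(C)CC2 | intermediate
27 | 1-[5,7-dihydroxy-2,2-dimethyl-6-[6-methyl-1-(4-methylphenyl)sulfonylheptyl]chroman-8-yl]-2-methylpropan-1-one, racemic | CC(C)C(=O)c1c(O)c(C(CCCCC(C)C)S(=O)(=O)c2ccc(C)cc2)c(O)c2c1OC(C)(C)CC2 | intermediate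
28 | 7-hydroxy-2,2-dimethyl-6-(6-methylheptylidene)-8-(2-methylpropanoyl)-3,4-dihydro-2H-chromen-5(6H)-one, the ring B o-quinone methide (formed in the flask) | CC(C)C(=O)C1=C(O)C(=CCCCCC(C)C)C(=O)C2=C1OC(C)(C)CC2 | intermediate
29 | (2R)-1-[6-[(1R)-1-[5,7-dihydroxy-2,2-dimethyl-8-(2-methylpropanoyl)chroman-6-yl]-6-methylheptyl]-5,7-dihydroxy-2,2-dimethylchroman-8-yl]-2-methylbutan-1-one | CC[C@@H](C)C(=O)c1c(O)c([C@H](CCCCC(C)C)c2c(O)c3c(c(C(=O)C(C)C)c2O)OC(C)(C)CC3)c(O)c2c1OC(C)(C)CC2 | target

**Summary**

Total step count: 11. Longest linear sequence: 8 steps (1, 2, 3, 4, 8, 9, 10, 11).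

Steps most likely to fail:

- Step 11. The uncatalysed addition of the ring A phenolate to the o-quinone methide may outrun the catalyst-bound pathway and give poor facial selectivity, and retro-addition under base may erode the bridge configuration. Fallback: setting out from 27 and 18, the coupling is run with K2CO3 alone in CH2Cl2–water. This should give 29 together with its bridge epimer, (2R)-1-[6-[(1S)-1-[5,7-dihydroxy-2,2-dimethyl-8-(2-methylpropanoyl)chroman-6-yl]-6-methylheptyl]-5,7-dihydroxy-2,2-dimethylchroman-8-yl]-2-methylbutan-1-one F1. Because the acyl centre is fixed, the two are diastereomers and should be separable by preparative HPLC. F1 is returned to the same basic medium, where retro-addition and re-addition should re-equilibrate the bridge, so the material comes back to the route at 29.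

- Step 10. Capture of the ionising carbinol by a second molecule of the phenol (symmetrical dimer formation) may outrun capture by sulfinate, or the sulfone may revert under the acidic conditions. Fallback: setting out from 24 and 25, condensation with 4-methylbenzenethiol (pyrrolidine and acetic acid as catalysts, EtOH, rt) should give the more robust sulfide 1-[5,7-dihydroxy-2,2-dimethyl-6-[6-methyl-1-(4-methylphenyl)sulfanylheptyl]chroman-8-yl]-2-methylpropan-1-one F2. Oxidation of F2 with KHSO5 (Oxone) in MeOH–water at 0 °C comes back to the route at 27.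

- Step 1. Wurtz-type homocoupling during Grignard formation, magnesium-halide-induced isomerisation of the oxirane before it is opened, or stalling of the ring closure in the magnesium-rich medium may intervene. Fallback: setting out from 1, alkylation of the lithium enolate of ethyl acetate (LDA, THF, −78 °C) gives ethyl 3-(2,4,6-trifluorophenyl)propanoate F3. Excess MeMgBr converts F3 into 2-methyl-4-(2,4,6-trifluorophenyl)butan-2-ol F4. KHMDS in THF at 60 °C closes the pyran ring by the same SNAr and comes back to the route at 6.

**Further compounds**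

F1 | step 11 | (2R)-1-[6-[(1S)-1-[5,7-dihydroxy-2,2-dimethyl-8-(2-methylpropanoyl)chroman-6-yl]-6-methylheptyl]-5,7-dihydroxy-2,2-dimethylchroman-8-yl]-2-methylbutan-1-one | CC[C@@H](C)C(=O)c1c(O)c([C@@H](CCCCC(C)C)c2c(O)c3c(c(C(=O)C(C)C)c2O)OC(C)(C)CC3)c(O)c2c1OC(C)(C)CC2
F2 | step 10 | 1-[5,7-dihydroxy-2,2-dimethyl-6-[6-methyl-1-(4-methylphenyl)sulfanylheptyl]chroman-8-yl]-2-methylpropan-1-one | CC(C)C(=O)c1c(O)c(C(CCCCC(C)C)Sc2ccc(C)cc2)c(O)c2c1OC(C)(C)CC2
F3 | step 1 | ethyl 3-(2,4,6-trifluorophenyl)propanoate | CCOC(=O)CCc1c(F)cc(F)cc1F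
F4 | step 1 | 2-methyl-4-(2,4,6-trifluorophenyl)butan-2-ol | CC(C)(O)CCc1c(F)cc(F)cc1F
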